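**Retrosynthetic overview**
Numbering: C1 is the ring carbon bearing OH and CH2OBz (C7), C2 the adjacent CH(OBz), C3=C4 the alkene, C5 the second CH(OBz), C6 the CH(OH). All four ring oxygens are cis.
The target comes from the C6 ketone by hydride addition. Its unit C1(OH)–C6(=O) is an α-ketol retron: moving the C1–C2 bond back to C6 takes C1 out of the ring. This leaves a cyclopentene C6–C2–C3=C4–C5 with the side chain C6(OH)–C1(=O)–CH2OBz.
Enabling feature: the segment C2(OBz)–C3=C4–C5(OBz) is cis and mirror-symmetric, so this cyclopentene is meso and its ring bonds C6–C2 and C6–C5 are enantiotopic. One catalyst-controlled 1,2-shift enlarges the ring, creates quaternary C1 and fixes the absolute configuration of C1, C2 and C5.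
The meso cyclopentene comes from tribenzoylation of a tetraol ketone. That ketone comes from a 6-siloxyfulvene by singlet-oxygen 1,4-dioxygenation (C2–O, C5–O) and hydroxyl-directed Rubottom oxidation (C6–O). The fulvene comes from sodium cyclopentadienide and a silyloxyacetate.
Ring order: the five-membered carbocycle is bought, a transient dioxabicycle is opened again, and the six-membered ring arises from the five-membered one in step 5. No other ring is made.

Key step: step 5

Assumption: the sense of induction of the copper–bis(oxazoline) catalyst on this meso substrate cannot be derived from precedent. Both ligand antipodes are equally available, and the one that furnishes the drawn configuration is used.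

Step 1
Reactants: 1 sodium cyclopentadienide; 2 methyl 2-[(tert-butyldimethylsilyl)oxy]acetate
Product: 4 5-[1,2-bis(tert-butyldimethylsilyloxy)ethylidene]cyclopenta-1,3-diene, via sodium acylcyclopentadienide 3 (not isolated)
Conditions: THF, reflux; volatiles removed; TBSCl, THF, 0 °C to rt
Reagents that add atoms: tert-butyldimethylsilyl chloride, CC(C)(C)[Si](C)(C)Cl
Why: Claisen-type C-acylation of the cyclopentadienide by the ester gives the delocalised 6-oxidofulvene anion (the released methoxide takes the acidic ring proton), and the hard silyl chloride then reacts at oxygen, as acyl chlorides do in the known preparation of 6-acyloxyfulvenes; no stereocentre is formed.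

Step 2
Reactants: 4 5-[1,2-bis(tert-butyldimethylsilyloxy)ethylidene]cyclopenta-1,3-diene
Product: 6 rac-cis-5-[1,2-bis(tert-butyldimethylsilyloxy)ethylidene]cyclopent-2-ene-1,4-diol, via fulvene endoperoxide 5 (not isolated)
Conditions: O2, rose bengal (cat.), thiourea, MeOH–CH2Cl2, visible light, −30 °C; Et3N-deactivated silica
Reagents that add atoms: dioxygen, O=O
Why: Singlet-oxygen [4+2] cycloaddition to the ring diene of a pentafulvene with in situ thiourea reduction of the O–O bond is the known route to 5-alkylidenecyclopent-2-ene-1,4-diols; both C–O bonds come from one O2 molecule bridging one face, so the two carbinol centres are necessarily cis, the cold reducing medium should outrun thermal rearrangement of the endoperoxide, and irradiation is stopped when the fulvene colour fades because the diene reacts much faster than the enol ether.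

Step 3
Reactants: 6 rac-cis-5-[1,2-bis(tert-butyldimethylsilyloxy)ethylidene]cyclopent-2-ene-1,4-diol
Product: 8 all-cis-1-(hydroxyacetyl)cyclopent-3-ene-1,2,5-triol (meso), via silyloxy ketone 7 (not isolated)
Conditions: mCPBA (1.0 equiv), 2,6-di-tert-butylpyridine, CH2Cl2, −40 °C; then Et3N·3HF, MeCN, 0 °C to rt
Reagents that add atoms: 3-chloroperoxybenzoic acid, O=C(OO)c1cccc(Cl)c1
Why: Rubottom oxidation in which the tetrasubstituted silyl enol ether is by far the most nucleophilic alkene and the peracid is held by hydrogen bonds to the two cis allylic hydroxyls (O–C–C=C dihedral about 60°), so oxygen should be delivered to their face and the new tertiary C–O bond set cis to both carbinol oxygens; the silyloxy-oxirane collapses to the ketone (the racemate becomes a meso compound), fluoride removes both silyl groups, and the hindered pyridine keeps the acid-labile bis-allylic diol from ionising.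

Step 4
Reactants: 8 all-cis-1-(hydroxyacetyl)cyclopent-3-ene-1,2,5-triol
Product: 9 meso-1-[(benzoyloxy)acetyl]-1-hydroxycyclopent-3-ene-2,5-diyl dibenzoate (three ring oxygens cis)
Conditions: BzCl (3.3 equiv), pyridine, CH2Cl2, −20 to 0 °C
Reagents that add atoms: benzoyl chloride, O=C(Cl)c1ccccc1
Why: Pyridine-mediated O-acylation esterifies the primary and the two secondary allylic hydroxyls while the tertiary hydroxyl, flanked by three substituted carbons, stays free; no stereocentre is touched and the quaternary α-carbon rules out β-elimination.

Step 5
Reactants: 9 meso-1-[(benzoyloxy)acetyl]-1-hydroxycyclopent-3-ene-2,5-diyl dibenzoate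
Product: 10 [(1R,2R,5S)-2,5-bis(benzoyloxy)-1-hydroxy-6-oxocyclohex-3-en-1-yl]methyl benzoate
Conditions: Cu(OTf)2 (10 mol%), t-Bu-box [2,2'-(propane-2,2-diyl)bis(4-tert-butyl-4,5-dihydrooxazole)] (11 mol%) of the handedness that delivers the (1R,2R,5S)-ketone, 4 Å molecular sieves, ClCH2CH2Cl, 40 °C; used at once
Reagents that add atoms: none
Why: Proposed new method: the cationic divalent-copper bis(oxazoline) complex binds the C6 hydroxyl and the C1 ketone oxygen of 9 as a five-membered chelate (O–C6–C1–O synperiplanar), which raises the electrophilicity of C1 (already activated by the α-benzoyloxy group), and the ring bond C6–C2 shifts suprafacially to C1 while the proton passes from O6 to O1, driven by release of cyclopentene strain and of the crowding at C6. The closest known reaction types are the chiral-Lewis-acid-catalysed enantioselective α-ketol (acyloin) ring expansion of 1-acylcycloalkanols and, for the stereochemical course, the Lewis-acid D-homoannulation of 17-hydroxy-20-ketosteroids; new here is the choice between two enantiotopic, oxygen-bearing allylic carbons of a meso substrate. No ring is closed by cyclisation: the five-membered ring C6–C2–C3–C4–C5 becomes the six-membered ring C1–C6 by a 1,2-shift through a three-centre transition state, and the migrating carbon keeps its configuration. C1 is the only new stereocentre: in the chelate O1 lies on the side of the former C6–OH, which is the face of the two benzoyloxy groups, so C1–OH ends cis to C2–OBz and C5–OBz with CH2OBz trans, and the ligand decides which ring carbon migrates and so fixes the absolute configuration of C1, C2 and C5 together. Regioselectivity is no issue because C6 carries only the two equivalent ring carbons besides OH and acyl; the selectivity needed is between enantiotopic groups, and it is secured by two-point binding in the twofold-symmetric ligand pocket, which twists the chelate so that only one C6–C bond aligns with the C1=O π* orbital. The reaction is stopped at full conversion and kept base-free, because a slower degenerate shift of CH2OBz from C1 to C6 would racemise 10 and enolisation at C5 would open the way to aromatisation.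

Step 6
Reactants: 10 [(1R,2R,5S)-2,5-bis(benzoyloxy)-1-hydroxy-6-oxocyclohex-3-en-1-yl]methyl benzoate
Product: 11 [(1S,2R,5S,6S)-2,5-bis(benzoyloxy)-1,6-dihydroxycyclohex-3-en-1-yl]methyl benzoate
Conditions: NaBH4, MeOH–CH2Cl2, −78 °C; AcOH quench at −78 °C
Reagents that add atoms: none
Why: Borohydride 1,2-reduction under substrate control: in the half-chair with CH2OBz equatorial the C1–OH and C5–OBz bonds are both axial on the lower face, so hydride should attack C6 axially from the open upper face, antiperiplanar to both C–O bonds (polar Felkin–Anh and torsional control agree) and away from all three ring oxygens, which places the new hydroxyl cis to them (6S); the protic non-chelating medium, the low temperature and the acidic quench suppress enolisation and benzoate migration.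

**Compound list**
1 | sodium cyclopentadienide | [Na+].c1cc[cH-]c1 | starting material
2 | methyl 2-[(tert-butyldimethylsilyl)oxy]acetate | COC(=O)CO[Si](C)(C)C(C)(C)C | starting material
3 | sodium [(tert-butyldimethylsilyloxy)acetyl]cyclopentadienide (6-oxidofulvene form) | [Na+].[O-]C(CO[Si](C)(C)C(C)(C)C)=C1C=CC=C1 | intermediate
4 | 5-[1,2-bis(tert-butyldimethylsilyloxy)ethylidene]cyclopenta-1,3-diene (6-siloxyfulvene) | CC(C)(C)[Si](C)(C)OCC(O[Si](C)(C)C(C)(C)C)=C1C=CC=C1 | intermediate
5 | 7-[1,2-bis(tert-butyldimethylsilyloxy)ethylidene]-2,3-dioxabicyclo[2.2.1]hept-5-ene (racemic; the two alkene orientations are mirror images and are left open) | CC(C)(C)[Si](C)(C)OCC(O[Si](C)(C)C(C)(C)C)=C1[C@H]2C=C[C@@H]1OO2 | intermediate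
6 | cis-5-[1,2-bis(tert-butyldimethylsilyloxy)ethylidene]cyclopent-2-ene-1,4-diol (racemic; alkene orientation left open for the same reason) | CC(C)(C)[Si](C)(C)OCC(O[Si](C)(C)C(C)(C)C)=C1[C@H](O)C=C[C@@H]1O | intermediate
7 | meso-1-[(tert-butyldimethylsilyloxy)acetyl]-1-(tert-butyldimethylsilyloxy)cyclopent-3-ene-2,5-diol, three ring oxygens cis | CC(C)(C)[Si](C)(C)OCC(=O)[C@@]1(O[Si](C)(C)C(C)(C)C)[C@H](O)C=C[C@@H]1O | intermediate
8 | meso-1-(hydroxyacetyl)cyclopent-3-ene-1,2,5-triol, three ring oxygens cis, acyl group trans to them | O=C(CO)[C@@]1(O)[C@H](O)C=C[C@@H]1O | intermediate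
9 | meso-(2R,5S)-1-[(benzoyloxy)acetyl]-1-hydroxycyclopent-3-ene-2,5-diyl dibenzoate, three ring oxygens cis | O=C(COC(=O)c1ccccc1)[C@@]2(O)[C@H](OC(=O)c3ccccc3)C=C[C@@H]2OC(=O)c4ccccc4 | intermediate
10 | [(1R,2R,5S)-2,5-bis(benzoyloxy)-1-hydroxy-6-oxocyclohex-3-en-1-yl]methyl benzoate | O=C(OC[C@@]1(O)[C@H](OC(=O)c2ccccc2)C=C[C@H](OC(=O)c2ccccc2)C1=O)c1ccccc1 | intermediate
11 | [(1S,2R,5S,6S)-2,5-bis(benzoyloxy)-1,6-dihydroxycyclohex-3-en-1-yl]methyl benzoate | O=C(OC[C@@]1(O)[C@H](OC(=O)c2ccccc2)C=C[C@H](OC(=O)c2ccccc2)[C@@H]1O)c1ccccc1 | target

Total step count: 6. Longest linear sequence: 6 steps.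

**Steps most likely to fail**

Step 5 (ring expansion). The catalyst may discriminate poorly between the two enantiotopic ring bonds. Enantiomeric purity may also erode through the degenerate CH2OBz shift during a migration slowed by the benzoyloxy groups. The fallback sets out from 9 and gives up asymmetric catalysis for a racemic synthesis with resolution.
- BF3·OEt2 in CH2Cl2 at 0 °C, the classical Lewis-acid α-ketol ring enlargement, should give 10 together with the mirror-image ketone F1.
- Borohydride reduction as in step 6 should give 11 together with the mirror-image diol F2.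
- Preparative chromatography on a polysaccharide chiral stationary phase separates the two, and the route is rejoined at 11.

Step 3 (Rubottom oxidation). Facial selectivity may be lost if hydrogen-bond guidance of the peracid is overridden. The bis-allylic diol may also ionise under the carboxylic acid that forms. The fallback sets out from 6 and replaces electrophilic epoxidation by acid-free, hydrogen-bond-directed osmylation (OsO4 cat., Me3NO·2H2O, CH2Cl2, 0 °C).
- The [3+2] addition to the enol ether on the hydroxyl face, followed by hydrolysis, gives a silyl hemiketal that loses silanol.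
- This should leave the all-cis mono-silylated hydroxy ketone F3.
- Et3N·3HF then frees the primary hydroxyl, and the route is rejoined at 8.

Step 6 (ketone reduction). Facial selectivity may be poor if hydride is partly delivered from the lower face through coordination to the C1 hydroxyl. The fallback sets out from 10 and turns that tendency into the control element.
- Hydroxyl-directed reduction with Me4NBH(OAc)3 in MeCN–AcOH (Saksena–Evans type) should give the trans-diol 6-epimer F4.
- Tf2O and pyridine convert its secondary hydroxyl into the C6 triflate F5.
- On warming, the trans C5 benzoate displaces triflate with inversion to give the cis-fused 2-phenyl-1,3-dioxolan-2-ylium triflate F6.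
- Water opens this ion to the cis-hydroxy benzoates, namely 11 and the C6-benzoate isomer F7.
- F7 is moved to the less hindered allylic oxygen by mild Et3N-catalysed acyl migration, and the route is rejoined at 11.

**Further compounds**
F1 | step 5 | [(1S,2S,5R)-2,5-bis(benzoyloxy)-1-hydroxy-6-oxocyclohex-3-en-1-yl]methyl benzoate (mirror image of 10) | O=C(OC[C@]1(O)[C@@H](OC(=O)c2ccccc2)C=C[C@@H](OC(=O)c2ccccc2)C1=O)c1ccccc1
F2 | step 5 | [(1R,2S,5R,6R)-2,5-bis(benzoyloxy)-1,6-dihydroxycyclohex-3-en-1-yl]methyl benzoate (mirror image of 11) | O=C(OC[C@]1(O)[C@@H](OC(=O)c2ccccc2)C=C[C@@H](OC(=O)c2ccccc2)[C@H]1O)c1ccccc1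
F3 | step 3 | meso-1-[(tert-butyldimethylsilyloxy)acetyl]cyclopent-3-ene-1,2,5-triol, three ring oxygens cis | CC(C)(C)[Si](C)(C)OCC(=O)[C@@]1(O)[C@H](O)C=C[C@@H]1O
F4 | step 6 | [(1S,2R,5S,6R)-2,5-bis(benzoyloxy)-1,6-dihydroxycyclohex-3-en-1-yl]methyl benzoate (6-epimer of 11) | O=C(OC[C@@]1(O)[C@H](OC(=O)c2ccccc2)C=C[C@H](OC(=O)c2ccccc2)[C@H]1O)c1ccccc1
F5 | step 6 | C6 trifluoromethanesulfonate of F4 | O=C(OC[C@@]1(O)[C@H](OC(=O)c2ccccc2)C=C[C@H](OC(=O)c2ccccc2)[C@H]1OS(=O)(=O)C(F)(F)F)c1ccccc1
F6 | step 6 | cis-fused 2-phenyl-1,3-dioxolan-2-ylium triflate spanning O5 and O6 | O=C(OC[C@@]1(O)[C@H](OC(=O)c2ccccc2)C=C[C@@H]2OC(c3ccccc3)=[O+][C@H]12)c1ccccc1.[O-]S(=O)(=O)C(F)(F)F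
F7 | step 6 | all-cis isomer of 11 with the benzoate on O6 and free hydroxyl on C5 | O=C(OC[C@@]1(O)[C@H](OC(=O)c2ccccc2)C=C[C@H](O)[C@@H]1OC(=O)c2ccccc2)c1ccccc1
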